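The readings are calculated from invented constants.

**One-step world.** In a one-step world each substrate passes once to its own product, and at low conversion the product excess records the ratio of the two rate constants, the selectivity factor; later it falls as the faster substrate is used up. The dusk flask has a single-handed catalyst, a racemate and a slow feed of partner.

all flasks: free catalyst 50 µM; added ligand 64 µM
- dusk: left-handed substrate 10 mM; right-handed substrate 10 mM; partner 12 mM (fed, over 25 h); the very flask that is asked about, followed so far; the fed solution adds 1.0 times the starting volume
- noon: left-handed substrate 5 mM; right-handed substrate 5 mM; partner 12 mM (fed, over 25 h); run made earlier; the fed solution adds 1.0 times the starting volume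
- flask: left-handed substrate 10 mM; right-handed substrate 10 mM; partner 12.0 mM (fed, over 25 h); the fed solution adds 1.0 times the starting volume; time 2.0 d

| run | time / h | left-handed product / % | right-handed product / % | left-handed substrate / % |
|---|---|---|---|---|
| dusk | 0.333 | 0.2 | 0.9 | 48.4 |
| dusk | 1.00 | 0.2 | 0.3 | 47.0 |
| dusk | 2.00 | 2.3 | 1.3 | 48.5 |
| dusk | 3.00 | 4.2 | 1.5 | 45.9 |
| dusk | 4.00 | 4.9 | 1.1 | 44.2 |
| noon | 1.50 | 0.9 | 0 | 48.5 |
| noon | 5.00 | 8.9 | 1.1 | 40.3 |
| noon | 8.00 | 16.2 | 0.2 | 35.1 |
| noon | 15.0 | 31.7 | 3.9 | 18.7 |
| noon | 20.0 | 38.1 | 7.7 | 10.5 |

(readings scatter by 1 percentage point)

1. excess of left-handed product over right-handed product in the product at 5.0 h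
2. excess of left-handed product over right-handed product in the product at 2.0 d
3. part of the left-handed substrate and right-handed substrate charged together that has reacted at 2.0 d

- free catalyst is single-handed; left-handed substrate and right-handed substrate are mirror images of each other, charged as a racemate, each of them at the stated concentration
- charges are per starting volume, the dose included; the dosed solution carries all of it
- steps thought possible: free catalyst + added ligand <-> idle complex; partner + free catalyst -> spent catalyst; left-handed product <-> right-handed product; partner + free catalyst + left-handed substrate -> free catalyst + left-handed product; partner + free catalyst + right-handed substrate -> free catalyst + right-handed product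
- an excess is the difference of the two amounts in percent of their sum
- an excess is below zero if the other one leads

**Bench rule.** The first three noon readings sum to a left-handed over right-handed product ratio of 20.0, a scattered reading. The rule holds the excess at that ratio less one over the ratio plus one, 90.5%.

**Its border.** At 20.0 h in the noon run, the left-handed substrate balance and that ratio give a no-leak excess of 82.6%, but the product readings give 66.4%. Replacing the growing product by its mean makes its mean age half the elapsed time. The leak clock, mean age over the natural logarithm of no-leak excess to read excess, pooled from the last two noon readings, is 55.9 h. Mean age over clock is 0.179 for that noon reading. In the dusk flask at 2.0 d, with product born on average at mid-feed, the age is 35.5 h and the ratio 0.635, which is past the border of the bench rule. Spreading births evenly over the feed raises the factor by 0.835%, but that test does not count product born after the feed, so this age stands only as a rough one.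

**Two estimates.** This reckoning gives 86.5% at 5.0 h and, from the noon no-leak excess, 43.8% at 2.0 d. The forecast says 81%, 63% and 52% reacted: “The noon product balance hints at slight product racemization, so I lower this to about 63%.” The two part by 19 percentage points at the later time.

**The result.** The dusk flask gives 86.8%, 47.3% and 50.7% reacted.

    free catalyst + added ligand ⇌ idle complex, settled at all times (K = 11500 M⁻¹)
    partner + free catalyst → spent catalyst (k = 0.0539 M⁻¹ min⁻¹)
    left-handed product ⇌ right-handed product (k = 1.29 × 10⁻⁴ min⁻¹)
    partner + free catalyst + left-handed substrate → free catalyst + left-handed product (k = 32600 M⁻² min⁻¹)
    partner + free catalyst + right-handed substrate → free catalyst + right-handed product (k = 1670 M⁻² min⁻¹)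

In this flask the two products have a relaxation half-life, both ways together, of 1.87 d, shorter than the 2.0 d of the run. Meanwhile left-handed substrate stands at 9.8% of its charge, less than the 89% of right-handed substrate. The clock's factor on this flask's own no-leak excess, 77.9%, gives 41.3%. On the neighbour with 30 mM of partner, a no-leak 46.6% becomes 24.7%, against a simulated 21.3%.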